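**Plan**
- Cuts: (a) C9′=C10′ of the triene (Julia–Kocienski, chain sulfone + C7 dienal). (b) CO2H back to a CH2OAc arm. (c) In one stroke the ring bonds C3–C4 and O1–C5, which opens the 1,2-dioxolane to a peroxycarbenium ion and a 1,1-disubstituted alkene.
- Enabling feature: in the ring O1–O2–C3–C4–C5, C3 already carries O2, so it can be a peroxide-stabilised cation. The bare C4H2 next to the fully substituted C5(CH3)(alkyl) is the imprint of H2C=C(CH3)R, which takes a cation at CH2 and offers a tertiary cation at C5 to O1.
- Forward: the C12 bromoalkene (step 1) and the silylperoxy ketal (steps 2–3) are joined and the only ring is closed in step 4. Then Br → PT-sulfone → triene (steps 5–7) and OAc → OH → CO2H (steps 8–9).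
- Stereochemistry: both quaternary centres (methyl groups cis) arise in step 4 under a confined chiral counter-anion, and the racemic ketal converges through the planar cation. Two E bonds come with the dienal and the third from the olefination.
- Helpers: Et3Si and OMe leave together in step 4. The acetate oxidation level keeps a carbonyl away from the cation. Br is a cation-proof stand-in for the triene.

Key step: step 4

Assumption: IDPi means a confined imidodiphosphorimidate Brønsted acid (two 3,3′-diaryl-BINOL phosphorus units bridged by nitrogen, N-triflyl groups), made from commercial BINOL by the standard sequence and used only as a catalyst; its sense of induction for this new ion pair cannot be predicted, so the catalyst enantiomer and its aryl groups are taken to be chosen by screening so that (3S,5R)-10 results.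

**Step 1**
Reactants: 1 1,8-dibromooctane (threefold excess); 2 2-methylallylmagnesium chloride
Product: 3 11-bromo-2-methylundec-1-ene
Conditions: Li2CuCl4 (2 mol %), THF, 0 °C
Reagents that add atoms: none
Why: Copper-catalysed sp3–sp3 cross-coupling of an allylic Grignard reagent with a primary bromide; the symmetric methallyl unit makes SN2 and SN2′ attack equivalent, the excess of 1 suppresses double coupling, and no stereocentre is formed.

**Step 2**
Reactants: 4 3-methylbut-3-en-1-yl acetate
Product: 6 3-hydroperoxy-3-methoxybutyl acetate (racemic), via carbonyl oxide of 4-acetoxybutan-2-one 5 (not isolated)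
Conditions: O3, MeOH–CH2Cl2, −78 °C
Reagents that add atoms: ozone [O-][O+]=O; methanol CO
Why: Ozonolysis in a participating solvent, in which the primary ozonide of a 1,1-disubstituted alkene splits to the more substituted carbonyl oxide 5 and methanol traps it as the α-methoxy hydroperoxide; the new ketal centre is racemic, which is harmless because step 4 erases it.

**Step 3**
Reactants: 6 3-hydroperoxy-3-methoxybutyl acetate
Product: 7 3-methoxy-3-[(triethylsilyl)peroxy]butyl acetate (racemic)
Conditions: Et3SiCl, imidazole, DMF, 0 °C
Reagents that add atoms: chlorotriethylsilane CC[Si](Cl)(CC)CC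
Why: Standard O-silylation of a hydroperoxide with silyl chloride/imidazole, which turns the acidic OOH into the latent oxygen nucleophile and silylium source needed in step 4 and leaves ketal and acetate untouched.

**Step 4**
Reactants: 7 3-methoxy-3-[(triethylsilyl)peroxy]butyl acetate; 3 11-bromo-2-methylundec-1-ene (1.5 equiv)
Product: 10 2-[(3S,5R)-5-(9-bromononyl)-3,5-dimethyl-1,2-dioxolan-3-yl]ethyl acetate, via triethylsilyl peroxycarbenium ion 8 (not isolated), via tertiary carbocation 9 (not isolated)
Conditions: IDPi acid (one enantiomer, 3 mol %), CH2Cl2–pentane, −78 °C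
Reagents that add atoms: none
Why: Proposed new method: the acid HX* (X* = IDPi anion) ionises the first molecules of 7 by protonating the methoxy group (the trace of methanol so formed is later silylated to the same Et3SiOMe), and from then on the silylated acid Et3Si–X* takes the methoxy group from either enantiomer of racemic 7 as Et3SiOMe and leaves the planar peroxycarbenium ion 8, CH3C(=O+–OSiEt3)CH2CH2OAc, inside the confined anion, the CH2 terminus of alkene 3 adds to its carbon (C4–C3 bond, Markovnikov) to give the tertiary cation 9, and the silylated outer peroxide oxygen captures C5 (O1–C5 bond) while Et3Si+ returns to X*, so that the silyl group of the substrate itself turns the catalyst over. The closest known reaction type is the formal [3+2] annulation of triethylsilylperoxy ketals with alkenes under stoichiometric SnCl4 or TiCl4, which gives racemic 1,2-dioxolanes; only the exchange of the achiral Lewis acid for silylium–IDPi ion-pair catalysis, established for oxocarbenium ions from acetals and small ketones, is new. The one ring closes by attack of oxygen on a fully formed tertiary cation, a five-membered closure that is formally 5-endo with respect to the former C4=C5 bond and is unrestricted because no π bond has to be approached. C3 is set in the C–C bond-forming event by the anion pocket, which has to tell CH3 from CH2CH2OAc on the cation, the task such anions solve in additions to 2-butanone-type oxocarbenium ions; C5 is set in the ring closure within the same ion pair, which has to tell CH3 from n-alkyl at a tertiary cationic carbon as in IDPi-catalysed hydroalkoxylation of 1,1-disubstituted alkenes, and since both pairs of groups are sterically alike no appreciable substrate bias is expected to oppose the catalyst. The step is stereoconvergent because ionisation erases the ketal stereocentre of 7. It needs reaction at one alkene only and a cation that lives long enough to be trapped, which the substrates secure by carrying Br in place of the nucleophilic triene, by holding the side arm at the acetate level so that no β-carbonyl group destabilises 8 or invites elimination, and by an ester oxygen too weakly nucleophilic to intercept 9.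

**Step 5**
Reactants: 10 2-[(3S,5R)-5-(9-bromononyl)-3,5-dimethyl-1,2-dioxolan-3-yl]ethyl acetate
Product: 11 2-[(3S,5R)-3,5-dimethyl-5-{9-[(1-phenyl-1H-tetrazol-5-yl)sulfanyl]nonyl}-1,2-dioxolan-3-yl]ethyl acetate
Conditions: 1-phenyl-1H-tetrazole-5-thiol, K2CO3, acetone, rt
Reagents that add atoms: 1-phenyl-1H-tetrazole-5-thiol Sc1nnnn1-c1ccccc1
Why: SN2 thioetherification of a primary bromide by a soft thiolate; the hindered di-tertiary peroxide has no α-hydrogen for Kornblum–DeLaMare fragmentation, and both it and the acetate tolerate carbonate in acetone, so both stereocentres are untouched.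

**Step 6**
Reactants: 11 the PT-sulfide acetate
Product: 12 2-[(3S,5R)-3,5-dimethyl-5-{9-[(1-phenyl-1H-tetrazol-5-yl)sulfonyl]nonyl}-1,2-dioxolan-3-yl]ethyl acetate
Conditions: (NH4)6Mo7O24·4H2O (10 mol %), 30 % aq H2O2, EtOH, 0 °C → rt
Reagents that add atoms: hydrogen peroxide OO
Why: Molybdate-catalysed sulfide-to-sulfone oxidation, an oxidising medium that cannot harm a dialkyl peroxide and meets no alkene at this stage.

**Step 7**
Reactants: 12 the PT-sulfone acetate; 13 (2E,4E)-hepta-2,4-dienal
Product: 15 2-[(3S,5R)-5-[(9E,11E,13E)-hexadeca-9,11,13-trien-1-yl]-3,5-dimethyl-1,2-dioxolan-3-yl]ethyl acetate, via potassium α-sulfonyl carbanion of the PT-sulfone acetate 14 (not isolated)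
Conditions: KHMDS (1.05 equiv), DME, −55 °C; then 13, −55 °C → rt, dark
Reagents that add atoms: none
Why: Julia–Kocienski olefination (addition, Smiles rearrangement, elimination), for which an alkyl PT-sulfone with potassium counter-ion in DME and a conjugated aldehyde should favour the E alkene; the two E bonds of 13 are carried over, and premetalation with one equivalent of base leaves the far less acidic acetate alone.

**Step 8**
Reactants: 15 the triene acetate
Product: 16 2-[(3S,5R)-5-[(9E,11E,13E)-hexadeca-9,11,13-trien-1-yl]-3,5-dimethyl-1,2-dioxolan-3-yl]ethanol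
Conditions: K2CO3 (0.2 equiv), MeOH, 0 °C → rt
Reagents that add atoms: none
Why: Carbonate-catalysed transesterification of a primary acetate, mild enough for the triene and for a peroxide that has no α-hydrogen and no acidifying carbonyl group next to it.

**Step 9**
Reactants: 16 the triene alcohol
Product: 18 2-[(3R,5R)-5-[(9E,11E,13E)-hexadeca-9,11,13-trien-1-yl]-3,5-dimethyl-1,2-dioxolan-3-yl]acetic acid (target), via (3R,5R) triene aldehyde 17 (not isolated)
Conditions: TEMPO (20 mol %), PhI(OAc)2 (2.2 equiv), MeCN–pH 7 buffer, 0 °C → rt, dark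
Reagents that add atoms: water O
Why: Oxoammonium (TEMPO)-catalysed oxidation of a primary alcohol through aldehyde 17 and its hydrate to the acid under near-neutral conditions that should spare triene and peroxide; no bond at C3 or C5 is touched, and the C3 descriptor changes from S to R only because the arm gains CIP priority.

**Compound list**
1 | 1,8-dibromooctane | BrCCCCCCCCBr | starting material
2 | 2-methylallylmagnesium chloride | C=C(C)C[Mg]Cl | starting material
3 | 11-bromo-2-methylundec-1-ene | C=C(C)CCCCCCCCCBr | intermediate
4 | 3-methylbut-3-en-1-yl acetate | C=C(C)CCOC(C)=O | starting material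
5 | carbonyl oxide of 4-acetoxybutan-2-one (not isolated) | CC(=[O+][O-])CCOC(C)=O | intermediate
6 | 3-hydroperoxy-3-methoxybutyl acetate (racemic) | CC(OC)(OO)CCOC(C)=O | intermediate
7 | 3-methoxy-3-[(triethylsilyl)peroxy]butyl acetate (racemic) | CC(OC)(OO[Si](CC)(CC)CC)CCOC(C)=O | intermediate
8 | triethylsilyl peroxycarbenium ion CH3C(=O+–OSiEt3)CH2CH2OAc, paired with the IDPi anion (not isolated) | CC(=[O+]O[Si](CC)(CC)CC)CCOC(C)=O | intermediate
9 | tertiary carbocation Et3SiOO–C(CH3)(CH2CH2OAc)–CH2–C+(CH3)(CH2)9Br after C4–C3 bond formation, C3 configured as in 10 (not isolated) | C[C+](CCCCCCCCCBr)C[C@](C)(CCOC(C)=O)OO[Si](CC)(CC)CC | intermediate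
10 | 2-[(3S,5R)-5-(9-bromononyl)-3,5-dimethyl-1,2-dioxolan-3-yl]ethyl acetate (methyl groups cis) | BrCCCCCCCCC[C@]1(C)C[C@](C)(CCOC(C)=O)OO1 | intermediate
11 | PT-sulfide acetate, (3S,5R) | c1ccc(cc1)-n1nnnc1SCCCCCCCCC[C@]2(C)C[C@](C)(CCOC(C)=O)OO2 | intermediate
12 | PT-sulfone acetate, (3S,5R) | c1ccc(cc1)-n1nnnc1S(=O)(=O)CCCCCCCCC[C@]2(C)C[C@](C)(CCOC(C)=O)OO2 | intermediate
13 | (2E,4E)-hepta-2,4-dienal | CC/C=C/C=C/C=O | starting material
14 | potassium α-sulfonyl carbanion of 12 (not isolated) | [K+].c1ccc(cc1)-n1nnnc1S(=O)(=O)[CH-]CCCCCCCC[C@]2(C)C[C@](C)(CCOC(C)=O)OO2 | intermediate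
15 | triene acetate, (3S,5R), 9E,11E,13E | CC/C=C/C=C/C=C/CCCCCCCC[C@]1(C)C[C@](C)(CCOC(C)=O)OO1 | intermediate
16 | triene alcohol, (3S,5R), 9E,11E,13E | CC/C=C/C=C/C=C/CCCCCCCC[C@]1(C)C[C@](C)(CCO)OO1 | intermediate
17 | triene aldehyde, 2-[(3R,5R)-5-[(9E,11E,13E)-hexadeca-9,11,13-trien-1-yl]-3,5-dimethyl-1,2-dioxolan-3-yl]acetaldehyde (not isolated) | CC/C=C/C=C/C=C/CCCCCCCC[C@]1(C)C[C@](C)(CC=O)OO1 | intermediate
18 | 2-[(3R,5R)-5-[(9E,11E,13E)-hexadeca-9,11,13-trien-1-yl]-3,5-dimethyl-1,2-dioxolan-3-yl]acetic acid | CC/C=C/C=C/C=C/CCCCCCCC[C@]1(C)C[C@](C)(CC(=O)O)OO1 | target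

**Totals**
Total steps: 9. Longest linear sequence: 8 (steps 2–9, from 4); step 1 is a one-step branch.

**Steps most likely to fail**

1. Step 4. What may go wrong: too little facial discrimination at C3 or C5 within the ion pair, deactivation of the silylium catalyst by the Lewis-basic acetate, or proton loss from the tertiary cation instead of ring closure.
Fallback (known chemistry; sets out from 7 and 3, returns at 10): 7 and 3 are combined with stoichiometric SnCl4 in CH2Cl2 at −78 °C, the established racemic annulation, which gives the bromo acetate as a mixture of all four stereoisomers F1. K2CO3/MeOH, then chromatographic removal of the trans-dimethyl pair, should give the racemic cis-dimethyl bromo alcohol F2. Steglich esterification with (S)-naproxen gives two diastereomeric esters, from which the (S)-naproxen ester of the (3S,5R) alcohol F3 is separated by chromatography or crystallisation. Methanolysis gives the enantiopure (3S,5R) bromo alcohol F4, and Ac2O/pyridine returns to 10.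

2. Step 7. What may go wrong: erosion of E selectivity at the new double bond, vinylogous deprotonation of the dienal by the sulfonyl anion, or self-condensation of the PT-sulfone.
Fallback (polarity reversed; sets out from 10 and 13, returns at 15): 10 is oxidised with Me3NO in DMSO at rt (Kornblum-type halide oxidation) to the (3S,5R) acetate aldehyde F5. Separately, 13 is reduced (NaBH4, MeOH, 0 °C) to (2E,4E)-hepta-2,4-dien-1-ol F6, which PBr3 converts into (2E,4E)-1-bromohepta-2,4-diene F7. An Arbuzov reaction with P(OEt)3 then gives diethyl [(2E,4E)-hepta-2,4-dien-1-yl]phosphonate F8. Horner–Wadsworth–Emmons olefination of F5 with lithiated F8 (LiHMDS, THF, −78 °C → rt), a reaction type that normally favours the E alkene with allylic phosphonates, gives 15.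

3. Step 9. What may go wrong: oxidative attack on or isomerisation of the triene, or β-elimination of the peroxide at the β-peroxy aldehyde stage.
Fallback (order of events changed so that no oxidant meets the triene; sets out from 12 and 13, returns at 18): 12 is deacetylated (K2CO3, MeOH) to the (3S,5R) sulfone alcohol F9, which is oxidised (TEMPO/PhI(OAc)2, aq MeCN) to the (3R,5R) sulfone acid F10. Julia–Kocienski olefination of F10 after double deprotonation (KHMDS, 2.1 equiv, DME, −55 °C) with 13 gives 18 directly. The carboxylate resists α-deprotonation and so protects the β-peroxide.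

**Further compounds**
F1 | step 4 | 2-[5-(9-bromononyl)-3,5-dimethyl-1,2-dioxolan-3-yl]ethyl acetate, all four stereoisomers | BrCCCCCCCCCC1(C)CC(C)(CCOC(C)=O)OO1
F2 | step 4 | racemic cis-dimethyl 2-[5-(9-bromononyl)-3,5-dimethyl-1,2-dioxolan-3-yl]ethanol | BrCCCCCCCCC[C@]1(C)C[C@](C)(CCO)OO1.BrCCCCCCCCC[C@@]1(C)C[C@@](C)(CCO)OO1
F3 | step 4 | 2-[(3S,5R)-5-(9-bromononyl)-3,5-dimethyl-1,2-dioxolan-3-yl]ethyl (S)-2-(6-methoxynaphthalen-2-yl)propanoate | BrCCCCCCCCC[C@]1(C)C[C@](C)(CCOC(=O)[C@@H](C)c2ccc3cc(OC)ccc3c2)OO1
F4 | step 4 | 2-[(3S,5R)-5-(9-bromononyl)-3,5-dimethyl-1,2-dioxolan-3-yl]ethanol | BrCCCCCCCCC[C@]1(C)C[C@](C)(CCO)OO1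
F5 | step 7 | 2-[(3S,5R)-3,5-dimethyl-5-(9-oxononyl)-1,2-dioxolan-3-yl]ethyl acetate | O=CCCCCCCCC[C@]1(C)C[C@](C)(CCOC(C)=O)OO1
F6 | step 7 | (2E,4E)-hepta-2,4-dien-1-ol | CC/C=C/C=C/CO
F7 | step 7 | (2E,4E)-1-bromohepta-2,4-diene | CC/C=C/C=C/CBr
F8 | step 7 | diethyl [(2E,4E)-hepta-2,4-dien-1-yl]phosphonate | CC/C=C/C=C/CP(=O)(OCC)OCC
F9 | step 9 | 2-[(3S,5R)-3,5-dimethyl-5-{9-[(1-phenyl-1H-tetrazol-5-yl)sulfonyl]nonyl}-1,2-dioxolan-3-yl]ethanol | c1ccc(cc1)-n1nnnc1S(=O)(=O)CCCCCCCCC[C@]2(C)C[C@](C)(CCO)OO2
F10 | step 9 | 2-[(3R,5R)-3,5-dimethyl-5-{9-[(1-phenyl-1H-tetrazol-5-yl)sulfonyl]nonyl}-1,2-dioxolan-3-yl]acetic acid | c1ccc(cc1)-n1nnnc1S(=O)(=O)CCCCCCCCC[C@]2(C)C[C@](C)(CC(=O)O)OO2
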